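**Strategy.** The ten-membered carbocycle is not closed; it is uncovered. The C1 ketone and the C6 lactone oxygen sit 1,6 across the ring, and C1–C6 with the C4 methyl map onto a toluene ring fused to a six-membered ring B (C1, C6–C10). All C7–C10 substituents are therefore set trans on a rigid tetralin, the arene is Birch-reduced, and one oxidative scission of the tetrasubstituted C1=C6 ring-fusion olefin merges rings A and B into the cyclodecene while delivering both carbonyls and the (Z)-C3=C4 olefin. The precursor is the hexahydronaphthalene carrying the C7 acetic acid, a C8 silyl ether and a compact C9/C14 acetonide.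

Key step: step 10

Remark: germacrane numbering of the target (C1–C15) is used for every intermediate and β means the face of the C7 side chain; the C1 carbinol made in step 11 is erased in step 15, so its configuration is left open, and aqueous quenches only supply protons.

Step 1
Reactants: 1 7-methyl-1-tetralone; 2 ethyl bromoacetate
Product: 4 ethyl 2-(7-methyl-3,4-dihydronaphthalen-1-yl)acetate, via Reformatsky hydroxy ester 3 (not isolated)
Conditions: Zn dust (TMSCl-activated), THF, reflux; 1 M HCl; crude, TsOH·H2O (cat.), PhMe, reflux, Dean–Stark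
Reagents that add atoms: none
Why: Reformatsky addition of the zinc enolate to the aryl ketone and acid-catalysed dehydration of the tertiary benzylic alcohol; equilibration under TsOH should favour the endocyclic styrene-type C7=C8 isomer over the exocyclic enoate, which suffers peri strain.

Step 2
Reactants: 4 ethyl 2-(7-methyl-3,4-dihydronaphthalen-1-yl)acetate
Product: 6 ethyl 2-[(1S,2S)-2-hydroxy-7-methyl-1,2,3,4-tetrahydronaphthalen-1-yl]acetate, via alkyl(isopinocampheyl)borane 5 (not isolated)
Conditions: IpcBH2 (prepared from (+)-α-pinene, 1.1 equiv), THF, −25 °C; then 30% H2O2, pH 7 phosphate buffer, 0 °C → rt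
Reagents that add atoms: hydrogen peroxide, OO
Why: Brown asymmetric hydroboration–oxidation: boron adds to the less substituted C8 and hydrogen to benzylic C7 on the same face, so the C7 branch and the C8 hydroxyl end trans, and the (+)-α-pinene-derived borane selects the alkene face in the sense known for 1-substituted cycloalkenes ((S)-carbinols), setting C7 and C8; the ester survives the low temperature and buffered oxidation.

Step 3
Reactants: 6 ethyl 2-[(1S,2S)-2-hydroxy-7-methyl-1,2,3,4-tetrahydronaphthalen-1-yl]acetate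
Product: 7 ethyl 2-[(1S,2S)-2-(tert-butyldimethylsilyloxy)-7-methyl-1,2,3,4-tetrahydronaphthalen-1-yl]acetate
Conditions: TBSCl, imidazole, DMF, rt
Reagents that add atoms: tert-butyldimethylsilyl chloride, CC(C)(C)[Si](C)(C)Cl
Why: Standard silylation of the secondary alcohol; TBS survives dissolving metal, ozone, hydride, amide base and mild acid and is the last group removed.

Step 4
Reactants: 7 ethyl 2-[(1S,2S)-2-(tert-butyldimethylsilyloxy)-7-methyl-1,2,3,4-tetrahydronaphthalen-1-yl]acetate
Product: 9 ethyl 2-[(1S,2S)-2-(tert-butyldimethylsilyloxy)-7-methyl-1,2-dihydronaphthalen-1-yl]acetate, via C10 benzylic bromide 8 (not isolated)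
Conditions: NBS (1.05 equiv), AIBN (cat.), NaHCO3, PhCF3, 80 °C; filter; DBU, PhMe, 60 °C
Reagents that add atoms: none
Why: Wohl–Ziegler bromination at the only secondary benzylic site C10 (the tertiary C7–H is deactivated by the neighbouring silyloxy- and ester-bearing carbons and its hindered radical is trapped slowly), then E2 loss of HBr, which can only go toward C9; no acid is present that could aromatise the allylic silyl ether.

Step 5
Reactants: 9 ethyl 2-[(1S,2S)-2-(tert-butyldimethylsilyloxy)-7-methyl-1,2-dihydronaphthalen-1-yl]acetate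
Product: 10 9β,10β-epoxide of 9 (epoxide anti to the C8 silyloxy group)
Conditions: DMDO (acetone solution, 1.2 equiv), CH2Cl2, −20 → 0 °C
Reagents that add atoms: dimethyldioxirane, CC1(C)OO1
Why: Electrophilic epoxidation with a neutral dioxirane; oxygen should be delivered to the face of the cis-disubstituted styrene opposite the adjacent allylic silyloxy group, setting C9–O trans to C8–O, and the acid-labile benzylic epoxide never meets a carboxylic acid.

Step 6
Reactants: 10 9β,10β-epoxide of 9
Product: 12 ethyl 2-[(1S,2R,3R,4R)-2-(tert-butyldimethylsilyloxy)-3-hydroxy-4-(hydroxymethyl)-7-methyl-1,2,3,4-tetrahydronaphthalen-1-yl]acetate, via C10 (isopropoxydimethylsilyl)methyl carbinol 11 (not isolated)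
Conditions: (i-PrO)Me2SiCH2MgCl (3 equiv), CuI (10 mol %), THF, −40 → −10 °C; aq. NH4Cl; crude, 30% H2O2, KF, KHCO3, THF/MeOH, rt
Reagents that add atoms: (isopropoxydimethylsilyl)methylmagnesium chloride, CC(C)O[Si](C)(C)C[Mg]Cl; hydrogen peroxide, OO
Why: Copper-catalysed SN2 opening of the aryl epoxide by Tamao's hydroxymethyl-anion equivalent at benzylic C10 (activated and remote from the silyloxy group) with inversion, placing C14 trans to the retained C9 hydroxyl, then Tamao–Fleming oxidation of the C–Si bond; the ester tolerates the sluggish silylmethyl Grignard at low temperature.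

Step 7
Reactants: 12 ethyl 2-[(1S,2R,3R,4R)-2-(tert-butyldimethylsilyloxy)-3-hydroxy-4-(hydroxymethyl)-7-methyl-1,2,3,4-tetrahydronaphthalen-1-yl]acetate
Product: 13 C9,C14-O-isopropylidene acetal of 12
Conditions: 2,2-dimethoxypropane, PPTS (cat.), CH2Cl2, rt
Reagents that add atoms: 2,2-dimethoxypropane, COC(C)(C)OC
Why: Acid-catalysed transketalisation of the 1,3-diol to the trans-fused six-membered acetonide, one compact group for C9–O and C14–O that is inert to lithium/ammonia and ozone and keeps the C10 flank of the future C1=C6 bond uncrowded.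

Step 8
Reactants: 13 C9,C14-O-isopropylidene acetal of 12
Product: 14 carboxylic acid of 13
Conditions: LiOH·H2O, THF/MeOH/H2O, rt; 1 M HCl to pH 4–5, 0 °C
Reagents that add atoms: lithium hydroxide, [Li+].[OH-]
Why: Saponification; a carboxylate (an ester would be reduced by lithium in ammonia) is needed for the next step, and silyl ether and acetal are base-stable.

Step 9
Reactants: 14 carboxylic acid of 13
Product: 15 Birch diene of 14 (hexahydronaphthalene with C1=C6 and C3=C4 olefins)
Conditions: Li (10 equiv), NH3(l)/THF, t-BuOH (8 equiv), −78 → −33 °C; solid NH4Cl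
Reagents that add atoms: none
Why: Birch reduction of the 1,2,4-trialkylbenzene: protonation occurs at the unsubstituted, para-related C2 and C5, leaving the three alkylated carbons sp2, so the tetrasubstituted C1=C6 and trisubstituted C3=C4 olefins appear together; the carboxylate, silyl ether, acetal (no benzylic C–O bond) and the four stereocentres are untouched.

Step 10
Reactants: 15 Birch diene of 14
Product: 18 ten-membered (Z)-cyclodec-3-ene-1,6-dione acid (7β-CH2CO2H; 8α-OTBS; 9β-O/C14-O acetonide), via primary ozonide 16 (not isolated), via bridged 1,2,4-trioxolane 17 (not isolated)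
Conditions: O3 (1.0 equiv, titrated CH2Cl2 solution added at −78 °C), CH2Cl2, −78 °C; then PPh3 (1.5 equiv), −78 °C → rt
Reagents that add atoms: ozone, [O-][O+]=O
Why: Ozone adds as a 1,3-dipole to the tetrasubstituted C1=C6 bond (16), which cycloreverts to a ketone and a carbonyl oxide held in one molecule and recombines to the bridged trioxolane 17 (the C12 acid may instead trap a C6 carbonyl oxide as an acyloxy hydroperoxide); PPh3 reduces either peroxide to the diketone. The closest known reaction type is the ozonolysis of Δ9,10-octalins and Birch-derived isotetralins to cyclodecane-1,6-diones. The ten-membered ring arises by scission of the bond shared by rings A and B, a ring-expanding fragmentation and not an end-to-end cyclisation, so no macrocyclisation is needed. No stereocentre is created; C7–C10 are untouched under neutral conditions and the Z geometry of C3=C4 is inherited from the six-membered ring. The selectivity required is chemoselectivity for the tetrasubstituted over the trisubstituted olefin; it rests on the higher electron density of the four-fold alkylated bond, on exactly one equivalent of ozone at −78 °C, and on the tied-back acetonide and single remote silyl ether, which leave the ring-fusion bond accessible.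

Step 11
Reactants: 18 ten-membered 1,6-diketone acid
Product: 19 1ξ,6β-dihydroxy acid
Conditions: LiBH(s-Bu)3 (L-Selectride, 4 equiv), THF, −78 °C; H2O2, pH 7 buffer, 0 °C; extraction at pH 6, used at once
Reagents that add atoms: none
Why: Ketone reduction by a bulky trialkylborohydride, which attacks medium-ring carbonyls from the ring periphery; at C6 this is the face anti to the C7–C8 ring bond with the C7 branch eclipsing the carbonyl, so the 6β-carbinol cis to the branch is expected (as with 2-substituted cycloalkanones), the configuration wanted for an invertive ring closure; the carboxylate is inert.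

Step 12
Reactants: 19 1ξ,6β-dihydroxy acid
Product: 20 1ξ-hydroxy-6α,12-olide (trans-fused γ-lactone)
Conditions: PPh3 (1.3 equiv), DIAD (1.3 equiv), THF (0.005 M, slow addition of 19), 0 °C → rt
Reagents that add atoms: none
Why: Mitsunobu lactonisation: the C6 alkoxyphosphonium is displaced by the C12 carboxylate in a 5-exo-tet SN2 with inversion, turning the 6β-carbinol into the 6α-oxygen of the trans-fused lactone (C6 as in the target); the C1 hydroxyl has no intramolecular partner at high dilution.

Step 13
Reactants: 20 1ξ-hydroxy-6α,12-olide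
Product: 21 11-(dimethylaminomethyl) lactone
Conditions: LiN(i-Pr)2 (LDA, 2.6 equiv), THF, −78 °C; Me2N=CH2+ I− (3 equiv), −78 → 0 °C; aq. NH4Cl
Reagents that add atoms: N,N-dimethylmethyleneiminium iodide, C=[N+](C)C.[I-]
Why: Mannich alkylation of the lactone lithium enolate with Eschenmoser's iminium salt (the C1 alkoxide forms first and takes the extra base); the new C11 centre is erased in the next step.

Step 14
Reactants: 21 11-(dimethylaminomethyl) lactone
Product: 23 11(13)-methylene lactone (1ξ-OH), via trimethylammonium iodide 22 (not isolated)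
Conditions: MeI (excess), MeOH, rt; evaporate; sat. aq. NaHCO3, CH2Cl2, rt
Reagents that add atoms: none
Why: Exhaustive N-methylation and Hofmann-type E1cB loss of trimethylamine give the α-methylene lactone without touching silyl ether, acetal or the free C1 hydroxyl.

Step 15
Reactants: 23 11(13)-methylene lactone (1ξ-OH)
Product: 24 1-ketone of 23
Conditions: Dess–Martin periodinane (1.5 equiv), NaHCO3, CH2Cl2, 0 °C → rt
Reagents that add atoms: none
Why: Dess–Martin oxidation of the only free hydroxyl restores the C1 ketone under buffered, non-enolising conditions (C3=C4 stays out of conjugation) while C9 is still masked, which distinguishes C1 from C9.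

Step 16
Reactants: 24 1-ketone of 23
Product: 25 9β,14-diol
Conditions: PPTS (0.2 equiv), MeOH, rt
Reagents that add atoms: none
Why: Mild acid-catalysed transketalisation removes the isopropylidene acetal; the secondary TBS ether and the lactone stay intact.

Step 17
Reactants: 25 9β,14-diol
Product: 27 10(14)-en-1-one with free 9β-OH, via primary C14 mesylate 26 (not isolated)
Conditions: MsCl (1.05 equiv), Et3N (3 equiv), CH2Cl2, −40 → 0 °C
Reagents that add atoms: none
Why: Chemoselective sulfonylation of the primary C14 hydroxyl and in situ E1cB elimination through the C1 enolate (mesylate leaves far more readily than the C9 hydroxyl) install the exocyclic C10=C14 enone and remove the C10 stereocentre.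

Step 18
Reactants: 27 10(14)-en-1-one with free 9β-OH; 28 angelic acid
Product: 29 9β-angelate (8α-OTBS)
Conditions: 28, 2,4,6-trichlorobenzoyl chloride, Et3N (1 equiv each), PhMe, rt; filter; 27, PhMe, 60 °C
Reagents that add atoms: none
Why: Yamaguchi-type acylation of the C9 hydroxyl by the preformed angelic 2,4,6-trichlorobenzoic mixed anhydride without free amine or DMAP, conditions under which the (Z)-2-methylbut-2-enoyl group should transfer without isomerisation to the tiglate; C9 keeps its configuration.

Step 19
Reactants: 29 9β-angelate (8α-OTBS)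
Product: 30 8α-alcohol (3,4-olefin precursor of the target)
Conditions: HF·pyridine, pyridine, THF, 0 °C → rt
Reagents that add atoms: none
Why: Fluoride cleavage of the secondary silyl ether under pyridine buffering, mild enough for the enone, both α-methylene carbonyl units and the angelate, and done before the acid-sensitive epoxide exists.

Step 20
Reactants: 30 8α-alcohol
Product: 31 target, (3S,4R,6R,7R,8R,9R)-9-angeloyloxy-3,4-epoxy-8-hydroxy-1-oxogermacra-10(14),11(13)-dien-6,12-olide
Conditions: DMDO (acetone solution, 1.1 equiv), CH2Cl2, −30 → 0 °C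
Reagents that add atoms: dimethyldioxirane, CC1(C)OO1
Why: Electrophilic epoxidation by a neutral dioxirane, chemoselective for the only electron-rich olefin (the other three C=C bonds are carbonyl-conjugated); syn oxygen transfer keeps C2 and C5 cis and is expected on the exposed outer face of C3=C4, anti to the C6–O bond of the trans-lactone, giving the 3β,4β-epoxide (3S,4R).

**Compound list**

1 | 7-methyl-1-tetralone | O=C1CCCc2ccc(C)cc12 | starting material
2 | ethyl bromoacetate | BrCC(=O)OCC | starting material
3 | ethyl 2-(1-hydroxy-7-methyl-1,2,3,4-tetrahydronaphthalen-1-yl)acetate (racemic, not isolated) | CCOC(=O)CC1(O)CCCc2ccc(C)cc12 | intermediate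
4 | ethyl 2-(7-methyl-3,4-dihydronaphthalen-1-yl)acetate | CCOC(=O)CC1=CCCc2ccc(C)cc12 | intermediate
5 | [(1R,2S)-1-(2-ethoxy-2-oxoethyl)-7-methyltetralin-2-yl](isopinocampheyl)borane (not isolated) | C[C@H]1[C@H](B[C@H]3CCc4ccc(C)cc4[C@@H]3CC(=O)OCC)C[C@@H]2C[C@H]1C2(C)C | intermediate
6 | ethyl 2-[(1S,2S)-2-hydroxy-7-methyl-1,2,3,4-tetrahydronaphthalen-1-yl]acetate | CCOC(=O)C[C@H]1c2cc(C)ccc2CC[C@@H]1O | intermediate
7 | ethyl 2-[(1S,2S)-2-(tert-butyldimethylsilyloxy)-7-methyl-1,2,3,4-tetrahydronaphthalen-1-yl]acetate | CCOC(=O)C[C@H]1c2cc(C)ccc2CC[C@@H]1O[Si](C)(C)C(C)(C)C | intermediate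
8 | C10 (tetralin C4) benzylic bromide of 7, both C10 epimers (not isolated) | CCOC(=O)C[C@H]1c2cc(C)ccc2C(Br)C[C@@H]1O[Si](C)(C)C(C)(C)C | intermediate
9 | ethyl 2-[(1S,2S)-2-(tert-butyldimethylsilyloxy)-7-methyl-1,2-dihydronaphthalen-1-yl]acetate | CCOC(=O)C[C@H]1c2cc(C)ccc2C=C[C@@H]1O[Si](C)(C)C(C)(C)C | intermediate
10 | 9β,10β-epoxide of 9, anti to the C8 silyloxy group | CCOC(=O)C[C@H]1c2cc(C)ccc2[C@H]3O[C@H]3[C@@H]1O[Si](C)(C)C(C)(C)C | intermediate
11 | all-trans tetralin with C10 CH2SiMe2(Oi-Pr) and free C9 hydroxyl (not isolated) | CCOC(=O)C[C@H]1c2cc(C)ccc2[C@H](C[Si](C)(C)OC(C)C)[C@@H](O)[C@@H]1O[Si](C)(C)C(C)(C)C | intermediate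
12 | ethyl 2-[(1S,2R,3R,4R)-2-(tert-butyldimethylsilyloxy)-3-hydroxy-4-(hydroxymethyl)-7-methyl-1,2,3,4-tetrahydronaphthalen-1-yl]acetate | CCOC(=O)C[C@H]1c2cc(C)ccc2[C@H](CO)[C@@H](O)[C@@H]1O[Si](C)(C)C(C)(C)C | intermediate
13 | C9,C14-O-isopropylidene acetal of 12 (trans-fused 1,3-dioxane) | CCOC(=O)C[C@H]1c2cc(C)ccc2[C@H](COC(C)(C)O3)[C@@H]3[C@@H]1O[Si](C)(C)C(C)(C)C | intermediate
14 | carboxylic acid of 13 | OC(=O)C[C@H]1c2cc(C)ccc2[C@H](COC(C)(C)O3)[C@@H]3[C@@H]1O[Si](C)(C)C(C)(C)C | intermediate
15 | Birch diene: hexahydronaphthalene acid with C1=C6 and C3=C4 olefins, ring B as in 14 | OC(=O)C[C@H]1C2=C(CC=C(C)C2)[C@H](COC(C)(C)O3)[C@@H]3[C@@H]1O[Si](C)(C)C(C)(C)C | intermediate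
16 | primary ozonide (1,2,3-trioxolane) across C1–C6 of 15 (not isolated) | OC(=O)C[C@H]1C23OOOC2(CC=C(C)C3)[C@H](COC(C)(C)O4)[C@@H]4[C@@H]1O[Si](C)(C)C(C)(C)C | intermediate
17 | bridged 1,2,4-trioxolane linking C1 and C6 (not isolated) | OC(=O)C[C@H]1C23OOC(O2)(CC=C(C)C3)[C@H](COC(C)(C)O4)[C@@H]4[C@@H]1O[Si](C)(C)C(C)(C)C | intermediate
18 | (Z)-cyclodec-3-ene-1,6-dione acid: C1 and C6 ketones, 7β-CH2CO2H, 8α-OTBS, 9β-O/C14-O acetonide | OC(=O)C[C@H]1C(=O)C/C(C)=C\CC(=O)[C@H](COC(C)(C)O2)[C@@H]2[C@@H]1O[Si](C)(C)C(C)(C)C | intermediate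
19 | 1ξ,6β-dihydroxy acid (C6–OH cis to the C7 branch) | OC(=O)C[C@H]1[C@@H](O)C/C(C)=C\CC(O)[C@H](COC(C)(C)O2)[C@@H]2[C@@H]1O[Si](C)(C)C(C)(C)C | intermediate
20 | 1ξ-hydroxy-6α,12-olide, trans-fused γ-lactone | O=C1C[C@H]2[C@H](O1)C/C(C)=C\CC(O)[C@H](COC(C)(C)O3)[C@@H]3[C@@H]2O[Si](C)(C)C(C)(C)C | intermediate
21 | 11-(dimethylaminomethyl) derivative of 20 (C11 epimers) | O=C1C(CN(C)C)[C@H]2[C@H](O1)C/C(C)=C\CC(O)[C@H](COC(C)(C)O3)[C@@H]3[C@@H]2O[Si](C)(C)C(C)(C)C | intermediate
22 | trimethylammonium iodide of 21 (not isolated) | O=C1C(C[N+](C)(C)C)[C@H]2[C@H](O1)C/C(C)=C\CC(O)[C@H](COC(C)(C)O3)[C@@H]3[C@@H]2O[Si](C)(C)C(C)(C)C.[I-] | intermediate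
23 | 11(13)-methylene lactone with 1ξ-OH | O=C1C(=C)[C@H]2[C@H](O1)C/C(C)=C\CC(O)[C@H](COC(C)(C)O3)[C@@H]3[C@@H]2O[Si](C)(C)C(C)(C)C | intermediate
24 | 1-ketone of 23 | O=C1C(=C)[C@H]2[C@H](O1)C/C(C)=C\CC(=O)[C@H](COC(C)(C)O3)[C@@H]3[C@@H]2O[Si](C)(C)C(C)(C)C | intermediate
25 | 9β,14-diol (acetonide removed) | O=C1C(=C)[C@H]2[C@H](O1)C/C(C)=C\CC(=O)[C@H](CO)[C@@H](O)[C@@H]2O[Si](C)(C)C(C)(C)C | intermediate
26 | primary C14 mesylate of 25 (not isolated) | O=C1C(=C)[C@H]2[C@H](O1)C/C(C)=C\CC(=O)[C@H](COS(C)(=O)=O)[C@@H](O)[C@@H]2O[Si](C)(C)C(C)(C)C | intermediate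
27 | 10(14)-en-1-one with 9β-OH and 8α-OTBS | O=C1C(=C)[C@H]2[C@H](O1)C/C(C)=C\CC(=O)C(=C)[C@@H](O)[C@@H]2O[Si](C)(C)C(C)(C)C | intermediate
28 | angelic acid, (Z)-2-methylbut-2-enoic acid | C/C=C(/C)C(=O)O | starting material
29 | 9β-angelate with 8α-OTBS | O=C1C(=C)[C@H]2[C@H](O1)C/C(C)=C\CC(=O)C(=C)[C@@H](OC(=O)/C(C)=C\C)[C@@H]2O[Si](C)(C)C(C)(C)C | intermediate
30 | 8α-alcohol, (Z)-3,4-olefin precursor of the target | O=C1C(=C)[C@H]2[C@H](O1)C/C(C)=C\CC(=O)C(=C)[C@@H](OC(=O)/C(C)=C\C)[C@@H]2O | intermediate
31 | CNP0348992.7, (3S,4R,6R,7R,8R,9R)-9-angeloyloxy-3,4-epoxy-8-hydroxy-1-oxogermacra-10(14),11(13)-dien-6,12-olide | C=C1C(=O)O[C@@H]2C[C@@]3(C)O[C@H]3CC(=O)C(=C)[C@@H](OC(=O)/C(C)=C\C)[C@H](O)[C@@H]12 | target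

**Step count and risk**

Total step count: 20. Longest linear sequence: 20 steps from 1 (28 is used as bought).

The three steps most likely to fail:

1. Step 10. Ozone discriminates only moderately between tetra- and trisubstituted olefins, and the C1=C6 bond is the more hindered one, so attack on C3=C4 or double cleavage may erode the chemoselectivity. The fallback sets out from 15 and separates recognition from cleavage. mCPBA (1.0 equiv, NaHCO3, CH2Cl2, −20 °C), which distinguishes the two olefin classes far more sharply (as in the central epoxidation of isotetralin), should give the C1–C6 epoxide F1. H5IO6 in aqueous THF at 0 °C then hydrolyses and cleaves it to 18, where the route resumes.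

2. Step 11. The face of the C6 carbonyl that the hydride reaches depends on the ring conformation; delivery to the other face (or partial retentive closure of 19) would lead to the cis-fused lactone after step 12. The fallback sets out from 18 and uses retention instead of inversion. A small hydride (NaBH4, CeCl3·7H2O, MeOH, −40 °C), able to use the conformer with an anti C5–C6–C7–C8 torsion, should give the 6α-hydroxy acid F2. F2 is closed with retention by brief acid treatment (PPTS, CH2Cl2, rt) directly to 20, skipping the Mitsunobu step. Either carbinol epimer therefore reaches 20.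

3. Step 20. Oxygen transfer to the Z olefin of a flexible ten-membered ring may show poor or reversed facial selectivity. The fallback sets out from 29 and inverts the face by a two-stage closure. NBS in THF/H2O at 0 °C forms the bromonium ion on the accessible face and water opens it anti at C4 to the bromohydrin F3 (4β-OH, 3α-Br). Ag2O in CH2Cl2 closes it to the silyl-protected epoxide F4 on the face opposite to direct epoxidation. Pyridine-buffered HF·pyridine then removes the TBS group to give 31.

**Further compounds**

F1 | step 10 | C1–C6 epoxide of 15 | OC(=O)C[C@H]1C23OC2(CC=C(C)C3)[C@H](COC(C)(C)O4)[C@@H]4[C@@H]1O[Si](C)(C)C(C)(C)C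
F2 | step 11 | 1ξ,6α-dihydroxy acid, C6 epimer of 19 | OC(=O)C[C@H]1[C@H](O)C/C(C)=C\CC(O)[C@H](COC(C)(C)O2)[C@@H]2[C@@H]1O[Si](C)(C)C(C)(C)C
F3 | step 20 | 3α-bromo-4β-hydroxy bromohydrin of 29 | O=C1C(=C)[C@H]2[C@H](O1)C[C@@](C)(O)[C@H](Br)CC(=O)C(=C)[C@@H](OC(=O)/C(C)=C\C)[C@@H]2O[Si](C)(C)C(C)(C)C
F4 | step 20 | 8-O-TBS ether of 31 | O=C1C(=C)[C@H]2[C@H](O1)C[C@@]3(C)O[C@H]3CC(=O)C(=C)[C@@H](OC(=O)/C(C)=C\C)[C@@H]2O[Si](C)(C)C(C)(C)C
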